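**Plan**
- Retrosynthesis: cut the C3 ester, return the C9 ketone to a silyl-protected (S)-carbinol, then cut the C6–C7 bond and the oxirane O–C5 bond together, giving a ring α-chloro ketone and an E-alkenyl metal.
- Enabling feature: C6 lies between quaternary C1 and C5, so it can be a ketone with no α-hydrogen, and its carbonyl oxygen becomes the oxirane oxygen of the 7-oxabicyclo[4.1.0]heptane.
- Forward: the cyclohexane ring comes intact from actinol (silylation, enol silylation, chlorination at C5); the C7–C10 chain comes from (S)-but-3-yn-2-ol as an E-alkenyl iodide.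
- The union at C6 closes the oxirane in the same flask; desilylation, allylic oxidation at C9 and myristoylation at C3 finish the route.
- Stereochemistry: C3 from actinol; C5 from the C–Cl centre by inversion; C6 from face-selective addition; the E alkene from syn hydrozirconation; the auxiliary C9 centre is removed by oxidation.

Key step: step 6

Assumption: megastigmane (ionone) numbering is used for the coupled compounds (C1 gem-dimethyl, C3 oxygen, C5/C6 oxirane carbons, C7–C10 chain), and the three starting materials are taken as purchasable in the stated enantiomeric form.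

**Step 1**
Reactants: 1 (4R,6R)-4-hydroxy-2,2,6-trimethylcyclohexanone (actinol)
Product: 2 (4R,6R)-4-(tert-butyldimethylsilyloxy)-2,2,6-trimethylcyclohexanone
Conditions: TBSCl, imidazole, DMF, rt
Reagents that add atoms: tert-butyldimethylsilyl chloride, CC(C)(C)[Si](C)(C)Cl
Why: Standard imidazole-promoted silylation of a secondary alcohol, which leaves the ketone and both stereocentres untouched.

**Step 2**
Reactants: 2 (4R,6R)-4-(tert-butyldimethylsilyloxy)-2,2,6-trimethylcyclohexanone
Product: 3 (4R)-4-(tert-butyldimethylsilyloxy)-2,6,6-trimethyl-1-(trimethylsilyloxy)cyclohex-1-ene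
Conditions: TMSOTf, Et3N, CH2Cl2, 0 °C → rt
Reagents that add atoms: trimethylsilyl triflate, C[Si](C)(C)OS(=O)(=O)C(F)(F)F
Why: Soft enolisation with silyl triflate and amine can give only one silyl enol ether because only one α-carbon carries hydrogen; the methyl-bearing stereocentre, no longer needed, is erased.

**Step 3**
Reactants: 3 (4R)-4-(tert-butyldimethylsilyloxy)-2,6,6-trimethyl-1-(trimethylsilyloxy)cyclohex-1-ene
Product: 4 (2S,4S)-4-(tert-butyldimethylsilyloxy)-2-chloro-2,6,6-trimethylcyclohexanone (chloride cis to silyloxy)
Conditions: NCS, THF, 0 °C → rt; chromatographic separation of the C2 epimers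
Reagents that add atoms: N-chlorosuccinimide, O=C1CCC(=O)N1Cl
Why: Electrophilic α-chlorination of a silyl enol ether gives the α-chloro ketone directly and cannot over-chlorinate since both α-carbons are then quaternary; the new centre is set by the face of attack, which is not expected to favour the needed sense reliably, so both epimers should form and the cis epimer is isolated and assigned by NOE.

**Step 4**
Reactants: 5 (S)-but-3-yn-2-ol
Product: 6 (S)-tert-butyl(but-3-yn-2-yloxy)dimethylsilane
Conditions: TBSCl, imidazole, CH2Cl2, 0 °C → rt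
Reagents that add atoms: tert-butyldimethylsilyl chloride, CC(C)(C)[Si](C)(C)Cl
Why: Standard silylation of a secondary propargylic alcohol without effect on the carbinol centre.

**Step 5**
Reactants: 6 (S)-tert-butyl(but-3-yn-2-yloxy)dimethylsilane
Product: 8 (S,E)-tert-butyl[(4-iodobut-3-en-2-yl)oxy]dimethylsilane, via alkenylzirconocene chloride 7 (not isolated)
Conditions: Cp2Zr(H)Cl, THF, rt, dark; then I2, 0 °C
Reagents that add atoms: iodine, II
Why: Hydrozirconation of a terminal alkyne is syn and places zirconium on the terminal carbon, and iodinolysis of the C–Zr bond goes with retention, so the E iodide should result.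

**Step 6**
Reactants: 4 (2S,4S)-4-(tert-butyldimethylsilyloxy)-2-chloro-2,6,6-trimethylcyclohexanone; 8 (S,E)-tert-butyl[(4-iodobut-3-en-2-yl)oxy]dimethylsilane
Product: 12 (3S,5R,6S,7E,9S)-3,9-bis(tert-butyldimethylsilyloxy)-5,6-epoxymegastigm-7-ene, via alkenyllithium 9 (not isolated), via alkenylcerium dichloride 10 (not isolated), via chlorohydrin 11 (not isolated)
Conditions: 8, t-BuLi (2 equiv), Et2O, −78 °C; anhydrous CeCl3, THF, −78 °C; 4, −78 → −20 °C; then NaOMe, MeOH, −20 °C → rt
Reagents that add atoms: none
Why: Iodine–lithium exchange with retention of the E geometry and transmetalation give a weakly basic alkenylcerium that adds 1,2 to the C6 carbonyl, which has no α-hydrogen and so cannot enolise; this combines the known organocerium addition to hindered ketones with the classical addition to an α-halo ketone and base closure of the halohydrin. In the chair of 4 with silyloxy and chloride equatorial, the C5 methyl and one C1 methyl are axial on the face anti to silyloxy, so the reagent should enter axially from the silyloxy face and set C6 with oxygen trans to chloride. Cerium alkoxides are poor nucleophiles, so methoxide in methanol is added to the same flask to free the tertiary alkoxide of 11, which displaces the tertiary chloride by 3-exo-tet SN2 closure through a twist conformer with O and Cl antiperiplanar. Inversion at C5 converts the chloride configuration into the (5R) oxirane carbon, so the oxirane ends anti to the C3 oxygen. The selectivity the step needs is facial: a Felkin–Anh-type attack anti to an axial C–Cl bond in the ring-flipped chair would give the cis chlorohydrin, which cannot close, and that chair is disfavoured because it carries chloride, silyloxy and a methyl group all axial on one face.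

**Step 7**
Reactants: 12 (3S,5R,6S,7E,9S)-3,9-bis(tert-butyldimethylsilyloxy)-5,6-epoxymegastigm-7-ene
Product: 13 (3S,5R,6S,7E,9S)-5,6-epoxymegastigm-7-ene-3,9-diol
Conditions: TBAF, THF, 0 °C → rt
Reagents that add atoms: none
Why: Fluoride cleaves both secondary silyl ethers under basic conditions, which the acid-sensitive vinyl oxirane should tolerate.

**Step 8**
Reactants: 13 (3S,5R,6S,7E,9S)-5,6-epoxymegastigm-7-ene-3,9-diol
Product: 14 (3S,5R,6S,7E)-5,6-epoxy-3-hydroxymegastigm-7-en-9-one
Conditions: activated MnO2 (excess), CH2Cl2, rt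
Reagents that add atoms: none
Why: Manganese dioxide oxidises allylic alcohols selectively, so only the C9 hydroxyl should go to the enone while the saturated C3 alcohol, the oxirane and the E alkene remain.

**Step 9**
Reactants: 14 (3S,5R,6S,7E)-5,6-epoxy-3-hydroxymegastigm-7-en-9-one; 15 tetradecanoyl chloride
Product: 16 (3S,5R,6S,7E)-5,6-epoxy-9-oxomegastigm-7-en-3-yl tetradecanoate (CNP0118807.1)
Conditions: Et3N, DMAP (cat.), CH2Cl2, 0 °C → rt
Reagents that add atoms: none
Why: DMAP-catalysed acylation of the one remaining secondary alcohol with amine present to trap HCl, which protects the oxirane from acid-induced rearrangement and touches no stereocentre.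

**Compound list**
1 | (4R,6R)-4-hydroxy-2,2,6-trimethylcyclohexanone (actinol) | O[C@H]1CC(C)(C)C(=O)[C@H](C)C1 | starting material
2 | (4R,6R)-4-(tert-butyldimethylsilyloxy)-2,2,6-trimethylcyclohexanone | CC(C)(C)[Si](C)(C)O[C@H]1CC(C)(C)C(=O)[C@H](C)C1 | intermediate
3 | (4R)-4-(tert-butyldimethylsilyloxy)-2,6,6-trimethyl-1-(trimethylsilyloxy)cyclohex-1-ene | CC(C)(C)[Si](C)(C)O[C@H]1CC(C)(C)C(O[Si](C)(C)C)=C(C)C1 | intermediate
4 | (2S,4S)-4-(tert-butyldimethylsilyloxy)-2-chloro-2,6,6-trimethylcyclohexanone, chloride cis to silyloxy | CC(C)(C)[Si](C)(C)O[C@H]1CC(C)(C)C(=O)[C@@](C)(Cl)C1 | intermediate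
5 | (S)-but-3-yn-2-ol | C[C@H](O)C#C | starting material
6 | (S)-tert-butyl(but-3-yn-2-yloxy)dimethylsilane | C[C@H](O[Si](C)(C)C(C)(C)C)C#C | intermediate
7 | chloro{(1E,3S)-3-[(tert-butyldimethylsilyl)oxy]but-1-en-1-yl}bis(cyclopentadienyl)zirconium, formed in the flask | C[C@H](O[Si](C)(C)C(C)(C)C)/C=C/[Zr](Cl)(C1C=CC=C1)C1C=CC=C1 | intermediate
8 | (S,E)-tert-butyl[(4-iodobut-3-en-2-yl)oxy]dimethylsilane | C[C@H](O[Si](C)(C)C(C)(C)C)/C=C/I | intermediate
9 | {(1E,3S)-3-[(tert-butyldimethylsilyl)oxy]but-1-en-1-yl}lithium, formed in the flask | C[C@H](O[Si](C)(C)C(C)(C)C)/C=C/[Li] | intermediate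
10 | dichloro{(1E,3S)-3-[(tert-butyldimethylsilyl)oxy]but-1-en-1-yl}cerium, formed in the flask | C[C@H](O[Si](C)(C)C(C)(C)C)/C=C/[Ce](Cl)Cl | intermediate
11 | (1S,2S,4S)-4-(tert-butyldimethylsilyloxy)-1-[(1E,3S)-3-(tert-butyldimethylsilyloxy)but-1-en-1-yl]-2-chloro-2,6,6-trimethylcyclohexan-1-ol, hydroxyl trans to chloride, formed in the flask as its cerium alkoxide | CC(C)(C)[Si](C)(C)O[C@H]1CC(C)(C)[C@@](O)(/C=C/[C@H](C)O[Si](C)(C)C(C)(C)C)[C@@](C)(Cl)C1 | intermediate
12 | (3S,5R,6S,7E,9S)-3,9-bis(tert-butyldimethylsilyloxy)-5,6-epoxymegastigm-7-ene, oxirane anti to the C3 oxygen | CC(C)(C)[Si](C)(C)O[C@H]1CC(C)(C)[C@]2(/C=C/[C@H](C)O[Si](C)(C)C(C)(C)C)O[C@]2(C)C1 | intermediate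
13 | (3S,5R,6S,7E,9S)-5,6-epoxymegastigm-7-ene-3,9-diol | O[C@H]1CC(C)(C)[C@]2(/C=C/[C@H](C)O)O[C@]2(C)C1 | intermediate
14 | (3S,5R,6S,7E)-5,6-epoxy-3-hydroxymegastigm-7-en-9-one | O[C@H]1CC(C)(C)[C@]2(/C=C/C(C)=O)O[C@]2(C)C1 | intermediate
15 | tetradecanoyl (myristoyl) chloride | CCCCCCCCCCCCCC(=O)Cl | starting material
16 | (3S,5R,6S,7E)-5,6-epoxy-9-oxomegastigm-7-en-3-yl tetradecanoate | CCCCCCCCCCCCCC(=O)O[C@H]1CC(C)(C)[C@]2(/C=C/C(C)=O)O[C@]2(C)C1 | target

**Step count**
Total: 9 steps. Longest linear sequence: 7 steps (1, 2, 3, 6, 7, 8, 9).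

**Steps most likely to fail**

1. Step 6. The reagent may add from the face anti to silyloxy, which leaves oxygen cis to chloride; the stalled alkoxide may then contract the ring instead of closing. Closure may also be slow because it needs a twist conformer.

2. Step 3. Chlorine may be delivered mainly to the face anti to the silyloxy group (axial attack on the half-chair), which would leave the needed cis epimer as the minor or an inseparable component; the tertiary chloride cannot be epimerised afterwards.

3. Step 5. Hydrometalation may be incomplete, and protonolysis of the alkenylzirconium by adventitious moisture would give the terminal alkene in place of the iodide. The fallback sets out from alkyne 6 and returns at 8. Palladium-catalysed hydrostannation (Bu3SnH, PdCl2(PPh3)2 cat., THF, 0 °C) should give, by syn addition with tin at the terminus, (S,E)-tert-butyldimethyl{[4-(tributylstannyl)but-3-en-2-yl]oxy}silane F1, which can be purified. Iododestannylation (I2, CH2Cl2, 0 °C) proceeds with retention and gives 8.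

**Further compounds**
F1 | step 5 | (S,E)-tert-butyldimethyl{[4-(tributylstannyl)but-3-en-2-yl]oxy}silane | C[C@H](O[Si](C)(C)C(C)(C)C)/C=C/[Sn](CCCC)(CCCC)CCCC
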